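The route disconnects ring B between C5 (the ring-fusion CH flanked by the quaternary carbons C4 and C10) and C6 (its ring-B methylene neighbour). In the precursor, C5 is the non-enolisable carbonyl of a ring-A cyclohexanone and C6 is an aldehyde at the end of the C10 side chain. A McMurry coupling joins them in one operation and closes ring B as a C5=C6 alkene, which hydrogenation turns into the trans fusion. C10 comes from an Ireland–Claisen chirality transfer from (S)-phorenol, C8 from methyl hydrogen (R)-3-methylglutarate, and the (E)-chloroalkene from chloride capture of an aryl-stabilised vinyl cation.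

Key step: step 7

Locants: the decalin numbering of the target is used for every intermediate. Ring A = C1, C2, C3, C4 (gem-dimethyl), C5, C10 (quaternary, CH3); ring B = C5, C6, C7, C8 (CH3), C9, C10; C11 = exocyclic C(Cl)Ar carbon; aryl carbons C1' to C6'.

Assumption: C9 is formed in step 5 as a mixture of epimers and stays so until it becomes sp2 in step 12; it carries no descriptor in the SMILES and RS in the names.

Assumption: the (S,S) antipode of the transfer-hydrogenation catalyst is taken to give the S carbinol by analogy with aryl ketones; if the sense is opposite, the (R,R) complex is used.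

Step 1
Reactants: 1 methyl hydrogen (R)-3-methylglutarate
Product: 3 (4S)-4-methyltetrahydro-2H-pyran-2-one, via hydroxy acid 2 (not isolated)
Conditions: LiBH4, THF, 0 °C to reflux; then 2 M HCl, rt
Reagents that add atoms: none
Why: chemoselective borohydride reduction, in which LiBH4 reduces the methyl ester but not the lithium carboxylate and acidification closes the δ-lactone, so the ester carbon becomes the future C6 while the C8 stereocenter is untouched.

Step 2
Reactants: 3 (4S)-4-methyltetrahydro-2H-pyran-2-one
Product: 4 (3R)-5-bromo-3-methylpentanoic acid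
Conditions: HBr (33% in AcOH), 60 °C
Reagents that add atoms: hydrogen bromide Br
Why: acid-promoted SN2 opening of the protonated lactone at its primary O–CH2 carbon by bromide gives the ω-bromo acid without touching the stereocenter (the descriptor changes only through the priority of bromine).

Step 3
Reactants: 5 ketoisophorone (2,6,6-trimethylcyclohex-2-ene-1,4-dione)
Product: 6 (S)-phorenol [(4S)-4-hydroxy-2,6,6-trimethylcyclohex-2-en-1-one]
Conditions: RuCl[(S,S)-TsDPEN](p-cymene) (1 mol%), HCO2H/Et3N (5:2), rt
Reagents that add atoms: none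
Why: Noyori asymmetric transfer hydrogenation reduces the unhindered enone carbonyl (future C2) and not the carbonyl shielded by the gem-dimethyl group (future C5), and the catalyst antipode sets the S carbinol that later relays its configuration to C10.

Step 4
Reactants: 6 (S)-phorenol; 4 (3R)-5-bromo-3-methylpentanoic acid
Product: 7 (1S)-3,5,5-trimethyl-4-oxocyclohex-2-en-1-yl (3R)-5-bromo-3-methylpentanoate
Conditions: DCC, DMAP (cat.), CH2Cl2, 0 °C to rt
Reagents that add atoms: none
Why: Steglich esterification of the secondary allylic alcohol under neutral conditions leaves both stereocenters and the primary bromide untouched.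

Step 5
Reactants: 7 (1S)-3,5,5-trimethyl-4-oxocyclohex-2-en-1-yl (3R)-5-bromo-3-methylpentanoate
Product: 11 methyl (2RS,3S)-5-bromo-3-methyl-2-[(1R)-1,3,3-trimethyl-2-oxocyclohex-5-en-1-yl]pentanoate, via silyl ketene acetal 8 (not isolated), via silyl ester 9 (not isolated), via carboxylic acid 10 (not isolated)
Conditions: LiN(iPr)2, Me3SiCl/Et3N (internal quench), THF, −78 °C, then 60 °C; 1 M HCl; then Me3SiCHN2, PhMe/MeOH, 0 °C
Reagents that add atoms: trimethylsilyldiazomethane C[Si](C)(C)C=[N+]=[N-]
Why: Ireland–Claisen rearrangement, in which the enolate is silylated before it can add to the enone or displace bromide and the ketene acetal then rearranges suprafacially across C2–C1=C10, so the C9–C10 bond forms on the face that carried the C2–O bond and the S carbinol is converted into the quaternary C10 of the target configuration (C9 forms as an inconsequential epimer mixture and the acid is methylated in the same flask).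

Step 6
Reactants: 11 methyl (2RS,3S)-5-bromo-3-methyl-2-[(1R)-1,3,3-trimethyl-2-oxocyclohex-5-en-1-yl]pentanoate
Product: 12 methyl (2RS,3S)-3-methyl-5-oxo-2-[(1R)-1,3,3-trimethyl-2-oxocyclohex-5-en-1-yl]pentanoate
Conditions: Me3NO (anhydrous), DMSO, rt
Reagents that add atoms: trimethylamine N-oxide C[N+](C)(C)[O-]
Why: Kornblum-type oxidation with an amine N-oxide, in which SN2 displacement of the primary bromide by the N-oxide oxygen and loss of trimethylammonium give the C6 aldehyde under neutral conditions that spare the ester, the β,γ-unsaturated ketone and both stereocenters.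

Step 7
Reactants: 12 methyl (2RS,3S)-3-methyl-5-oxo-2-[(1R)-1,3,3-trimethyl-2-oxocyclohex-5-en-1-yl]pentanoate
Product: 14 methyl (1RS,2S,8aR)-2,5,5,8a-tetramethyl-1,2,3,5,6,8a-hexahydronaphthalene-1-carboxylate, via TiCl2 pinacolate 13 (not isolated)
Conditions: TiCl3·1.5DME, Zn–Cu couple, DME, reflux; 12 added slowly by syringe pump
Reagents that add atoms: none
Why: McMurry coupling: low-valent titanium transfers single electrons to the C6 aldehyde and the C5 ketone, the two ketyl carbons join to the titanium-bound pinacolate 13, and at reflux the oxophilic metal strips both oxygens to leave the C5=C6 alkene. The closest known reaction type is the intramolecular keto-aldehyde McMurry cyclisation to cycloalkenes. Ring B closes as a six-membered carbocycle by direct union of its two terminal carbonyl carbons, both of which become ring members. No stereocenter is created, because C5 and C6 become sp2 (C5 is set in step 8) and C8 and C10 are not touched. The step needs the ketone–aldehyde pair to couple in preference to the C11 ester and to a second molecule; ester coupling is far slower and would close a five-membered ring at a neopentyl ester, and slow addition keeps the reaction intramolecular. The substrate secures the rest: C5, flanked by the quaternary C4 and C10, cannot enolise or eliminate, and electron transfer from the metal surface is not blocked by the shielding that would stop a bulky nucleophile.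

Step 8
Reactants: 14 methyl (1RS,2S,8aR)-2,5,5,8a-tetramethyl-1,2,3,5,6,8a-hexahydronaphthalene-1-carboxylate
Product: 15 methyl (1RS,2S,4aS,8aS)-2,5,5,8a-tetramethyldecahydronaphthalene-1-carboxylate
Conditions: H2 (4 bar), PtO2, AcOH, rt
Reagents that add atoms: none
Why: heterogeneous catalytic hydrogenation reduces the ring-A C1=C2 alkene and the hindered C5=C6 alkene, and hydrogen should reach C5 from the α face because the axial C10 and C8 methyl groups cover the β face, which sets the trans ring fusion (5S).

Step 9
Reactants: 16 5-bromovanillin (3-bromo-4-hydroxy-5-methoxybenzaldehyde)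
Product: 18 2-bromo-6-methoxybenzene-1,4-diol, via aryl formate 17 (not isolated)
Conditions: H2O2 (30% aq), NaOH, H2O/THF, 0 °C to rt; then HCl
Reagents that add atoms: hydrogen peroxide OO
Why: Dakin oxidation, in which the para-hydroxy group drives aryl migration in the peroxide adduct of the aldehyde and hydrolysis of the formate gives the hydroquinone with the bromine, methoxy and two oxygen positions required for the aryl ring.

Step 10
Reactants: 18 2-bromo-6-methoxybenzene-1,4-diol
Product: 19 1-bromo-2,3,5-trimethoxybenzene
Conditions: MeI, K2CO3, acetone, reflux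
Reagents that add atoms: iodomethane CI
Why: Williamson O-methylation masks both phenols as methyl ethers, which survive the aryllithium, enolate and cationic steps and cannot take part in the later vinyl cation.

Step 11
Reactants: 15 methyl (1RS,2S,4aS,8aS)-2,5,5,8a-tetramethyldecahydronaphthalene-1-carboxylate; 19 1-bromo-2,3,5-trimethoxybenzene
Product: 21 [(1RS,2S,4aS,8aS)-2,5,5,8a-tetramethyldecahydronaphthalen-1-yl](2,3,5-trimethoxyphenyl)methanone, via aryllithium 20 (not isolated)
Conditions: 19, n-BuLi, THF, −78 °C; then 15, −78 °C to 0 °C; NH4Cl (aq)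
Reagents that add atoms: none
Why: bromine–lithium exchange followed by acyl substitution of the ester, where the α-branched ketone next to quaternary C10 should be too hindered for a second addition of the ortho-substituted aryllithium, so the reaction stops at the aryl ketone.

Step 12
Reactants: 21 [(1RS,2S,4aS,8aS)-2,5,5,8a-tetramethyldecahydronaphthalen-1-yl](2,3,5-trimethoxyphenyl)methanone
Product: 23 [(2S,4aS,8aS)-2,5,5,8a-tetramethyloctahydronaphthalen-1(2H)-ylidene](2,3,5-trimethoxyphenyl)methyl trifluoromethanesulfonate (E/Z mixture), via potassium enolate 22 (not isolated)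
Conditions: KN(SiMe3)2, THF, −78 °C to 0 °C; then PhNTf2, 0 °C to rt
Reagents that add atoms: N-phenylbis(trifluoromethanesulfonimide) O=S(=O)(N(c1ccccc1)S(=O)(=O)C(F)(F)F)C(F)(F)F
Why: enolisation at C9, the only α-carbon that bears hydrogen, and O-sulfonylation give the tetrasubstituted enol triflate and erase the C9 stereocenter, and its E/Z ratio does not matter because both isomers ionise to the same cation in the next step.

Step 13
Reactants: 23 [(2S,4aS,8aS)-2,5,5,8a-tetramethyloctahydronaphthalen-1(2H)-ylidene](2,3,5-trimethoxyphenyl)methyl trifluoromethanesulfonate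
Product: 25 1-{(E)-chloro[(2S,4aS,8aS)-2,5,5,8a-tetramethyloctahydronaphthalen-1(2H)-ylidene]methyl}-2,3,5-trimethoxybenzene, via vinyl cation 24 (not isolated)
Conditions: Bu4NCl (5 equiv), (CF3)2CHOH, 50 °C
Reagents that add atoms: tetrabutylammonium chloride [Cl-].CCCC[N+](CCCC)(CCCC)CCCC
Why: vinylic SN1 substitution, in which the triflate ionises to a linear α-aryl vinyl cation stabilised by the ortho-methoxy aryl ring and chloride enters in the plane of the C9 substituents from the C8 side (past the equatorial C8–H) and not from the side blocked by quaternary C10 and its C1 methylene, which should give the E alkene with chlorine syn to C8 from either triflate isomer.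

Step 14
Reactants: 25 1-{(E)-chloro[(2S,4aS,8aS)-2,5,5,8a-tetramethyloctahydronaphthalen-1(2H)-ylidene]methyl}-2,3,5-trimethoxybenzene
Product: 27 2-{(E)-chloro[(2S,4aS,8aS)-2,5,5,8a-tetramethyloctahydronaphthalen-1(2H)-ylidene]methyl}-6-methoxybenzene-1,4-diol (target), via quinone 26 (not isolated)
Conditions: (NH4)2Ce(NO3)6, MeCN/H2O, 0 °C; then Na2S2O4, H2O/EtOAc, rt
Reagents that add atoms: water O
Why: oxidative demethylation with tetravalent cerium converts the para-related C2' and C5' methoxy groups into the methoxy-para-quinone while the C3' methoxy group stays, and dithionite reduces the quinone to the hydroquinone without touching the chloroalkene.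

Compound list

1 | methyl hydrogen (R)-3-methylglutarate [(3R)-5-methoxy-3-methyl-5-oxopentanoic acid] | OC(=O)C[C@@H](C)CC(=O)OC | starting material
2 | (3S)-5-hydroxy-3-methylpentanoic acid | OC(=O)C[C@@H](C)CCO | intermediate
3 | (4S)-4-methyltetrahydro-2H-pyran-2-one | O=C1C[C@@H](C)CCO1 | intermediate
4 | (3R)-5-bromo-3-methylpentanoic acid | OC(=O)C[C@@H](C)CCBr | intermediate
5 | ketoisophorone (2,6,6-trimethylcyclohex-2-ene-1,4-dione) | CC1=CC(=O)CC(C)(C)C1=O | starting material
6 | (S)-phorenol [(4S)-4-hydroxy-2,6,6-trimethylcyclohex-2-en-1-one] | CC1=C[C@@H](O)CC(C)(C)C1=O | intermediate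
7 | (1S)-3,5,5-trimethyl-4-oxocyclohex-2-en-1-yl (3R)-5-bromo-3-methylpentanoate | CC1=C[C@@H](OC(=O)C[C@@H](C)CCBr)CC(C)(C)C1=O | intermediate
8 | trimethylsilyl ketene acetal of ester 7 (C9=C11 geometry not defined) | CC1=C[C@@H](OC(O[Si](C)(C)C)=C[C@@H](C)CCBr)CC(C)(C)C1=O | intermediate
9 | trimethylsilyl (2RS,3S)-5-bromo-3-methyl-2-[(1R)-1,3,3-trimethyl-2-oxocyclohex-5-en-1-yl]pentanoate | C[Si](C)(C)OC(=O)C([C@@H](C)CCBr)[C@@]1(C)C=CCC(C)(C)C1=O | intermediate
10 | (2RS,3S)-5-bromo-3-methyl-2-[(1R)-1,3,3-trimethyl-2-oxocyclohex-5-en-1-yl]pentanoic acid | OC(=O)C([C@@H](C)CCBr)[C@@]1(C)C=CCC(C)(C)C1=O | intermediate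
11 | methyl (2RS,3S)-5-bromo-3-methyl-2-[(1R)-1,3,3-trimethyl-2-oxocyclohex-5-en-1-yl]pentanoate | COC(=O)C([C@@H](C)CCBr)[C@@]1(C)C=CCC(C)(C)C1=O | intermediate
12 | methyl (2RS,3S)-3-methyl-5-oxo-2-[(1R)-1,3,3-trimethyl-2-oxocyclohex-5-en-1-yl]pentanoate | COC(=O)C([C@@H](C)CC=O)[C@@]1(C)C=CCC(C)(C)C1=O | intermediate
13 | TiCl2 pinacolate: cyclic TiCl2 diolate of the C5,C6-diol of ester 14 (C5 and C6 configuration not defined) | COC(=O)C1[C@@H](C)CC2O[Ti](Cl)(Cl)OC23C(C)(C)CC=C[C@]13C | intermediate
14 | methyl (1RS,2S,8aR)-2,5,5,8a-tetramethyl-1,2,3,5,6,8a-hexahydronaphthalene-1-carboxylate | COC(=O)C1[C@@H](C)CC=C2C(C)(C)CC=C[C@]12C | intermediate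
15 | methyl (1RS,2S,4aS,8aS)-2,5,5,8a-tetramethyldecahydronaphthalene-1-carboxylate | COC(=O)C1[C@@H](C)CC[C@H]2C(C)(C)CCC[C@]12C | intermediate
16 | 5-bromovanillin (3-bromo-4-hydroxy-5-methoxybenzaldehyde) | COc1cc(C=O)cc(Br)c1O | starting material
17 | 3-bromo-4-hydroxy-5-methoxyphenyl formate | COc1cc(OC=O)cc(Br)c1O | intermediate
18 | 2-bromo-6-methoxybenzene-1,4-diol | COc1cc(O)cc(Br)c1O | intermediate
19 | 1-bromo-2,3,5-trimethoxybenzene | COc1cc(OC)cc(Br)c1OC | intermediate
20 | (2,3,5-trimethoxyphenyl)lithium | COc1cc(OC)cc([Li])c1OC | intermediate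
21 | [(1RS,2S,4aS,8aS)-2,5,5,8a-tetramethyldecahydronaphthalen-1-yl](2,3,5-trimethoxyphenyl)methanone | COc1cc(OC)cc(C(=O)C2[C@@H](C)CC[C@H]3C(C)(C)CCC[C@]23C)c1OC | intermediate
22 | potassium enolate of ketone 21 | COc1cc(OC)cc(C([O-])=C2[C@@H](C)CC[C@H]3C(C)(C)CCC[C@]23C)c1OC.[K+] | intermediate
23 | [(2S,4aS,8aS)-2,5,5,8a-tetramethyloctahydronaphthalen-1(2H)-ylidene](2,3,5-trimethoxyphenyl)methyl trifluoromethanesulfonate (E/Z mixture) | COc1cc(OC)cc(C(OS(=O)(=O)C(F)(F)F)=C2[C@@H](C)CC[C@H]3C(C)(C)CCC[C@]23C)c1OC | intermediate
24 | α-(2,3,5-trimethoxyphenyl)vinyl cation from 23 | COc1cc(OC)cc([C+]=C2[C@@H](C)CC[C@H]3C(C)(C)CCC[C@]23C)c1OC | intermediate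
25 | 1-{(E)-chloro[(2S,4aS,8aS)-2,5,5,8a-tetramethyloctahydronaphthalen-1(2H)-ylidene]methyl}-2,3,5-trimethoxybenzene | COc1cc(OC)cc(/C(Cl)=C2/[C@@H](C)CC[C@H]3C(C)(C)CCC[C@]23C)c1OC | intermediate
26 | 2-{(E)-chloro[(2S,4aS,8aS)-2,5,5,8a-tetramethyloctahydronaphthalen-1(2H)-ylidene]methyl}-6-methoxycyclohexa-2,5-diene-1,4-dione | COC1=CC(=O)C=C(/C(Cl)=C2/[C@@H](C)CC[C@H]3C(C)(C)CCC[C@]23C)C1=O | intermediate
27 | 2-{(E)-chloro[(2S,4aS,8aS)-2,5,5,8a-tetramethyloctahydronaphthalen-1(2H)-ylidene]methyl}-6-methoxybenzene-1,4-diol (CNP0162917.1) | COc1cc(O)cc(/C(Cl)=C2/[C@@H](C)CC[C@H]3C(C)(C)CCC[C@]23C)c1O | target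

Total step count: 14.
Longest linear sequence: 11 steps (steps 1, 2, 4, 5, 6, 7, 8, 11, 12, 13, 14).

Steps most likely to fail

1. Step 13. Ionisation of the triflate may be too slow, or the vinyl cation may be captured by the solvent or without a clear preference for the C8 side. The fallback sets out from ketone 21 and converts it directly into the vinyl chloride by chlorodehydration with the triphenyl phosphite–chlorine adduct ((PhO)3P, Cl2, Et3N, CH2Cl2, −20 °C), which activates the carbonyl oxygen as a phosphonium leaving group before chloride delivery and loss of the C9 hydrogen. After chromatographic purification it comes back at 25 and makes no new compound.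

2. Step 7. The shielded C5 ketyl may fail to couple, so that the aldehyde is simply reduced or dimerises, or the ketyl next to the ring-A alkene may rearrange. The fallback sets out from bromide 11: SmI2 with HMPA in THF (intramolecular Barbier addition of the C6 organosamarium to the C5 ketone) gives the tertiary alcohol methyl (1RS,2S,4aRS,8aR)-4a-hydroxy-2,5,5,8a-tetramethyl-1,2,3,4,4a,5,6,8a-octahydronaphthalene-1-carboxylate F1. Dehydration with SOCl2/pyridine, where only C6 offers a β-hydrogen, comes back at 14.

3. Step 5. The ester enolate may add to the enone or expel the allylic carboxylate before it is silylated, or the rearrangement onto the electron-poor enone α-carbon may stall. The fallback sets out from ester 7 and removes the enone first: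
   - Luche reduction (NaBH4, CeCl3·7H2O, MeOH) of the C5 carbonyl gives the C5 allylic alcohol F2.
   - Et3SiOTf/2,6-lutidine gives its triethylsilyl ether F3.
   - The same Ireland–Claisen/methylation sequence, now on an electron-rich allyl system, gives the rearranged methyl ester F4.
   - HF·pyridine gives the C5 alcohol F5.
   - Dess–Martin oxidation comes back at 11.

Further compounds
F0 | step 13 | none | none
F1 | step 7 | methyl (1RS,2S,4aRS,8aR)-4a-hydroxy-2,5,5,8a-tetramethyl-1,2,3,4,4a,5,6,8a-octahydronaphthalene-1-carboxylate | COC(=O)C1[C@@H](C)CCC2(O)C(C)(C)CC=C[C@]12C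
F2 | step 5 | (1S,4RS)-4-hydroxy-3,5,5-trimethylcyclohex-2-en-1-yl (3R)-5-bromo-3-methylpentanoate | CC1=C[C@@H](OC(=O)C[C@@H](C)CCBr)CC(C)(C)C1O
F3 | step 5 | (1S,4RS)-3,5,5-trimethyl-4-(triethylsilyloxy)cyclohex-2-en-1-yl (3R)-5-bromo-3-methylpentanoate | CC1=C[C@@H](OC(=O)C[C@@H](C)CCBr)CC(C)(C)C1O[Si](CC)(CC)CC
F4 | step 5 | methyl (2RS,3S)-5-bromo-3-methyl-2-[(1R,2RS)-1,3,3-trimethyl-2-(triethylsilyloxy)cyclohex-5-en-1-yl]pentanoate | COC(=O)C([C@@H](C)CCBr)[C@@]1(C)C=CCC(C)(C)C1O[Si](CC)(CC)CC
F5 | step 5 | methyl (2RS,3S)-5-bromo-2-[(1R,2RS)-2-hydroxy-1,3,3-trimethylcyclohex-5-en-1-yl]-3-methylpentanoate | COC(=O)C([C@@H](C)CCBr)[C@@]1(C)C=CCC(C)(C)C1O
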